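**Plan**

- Retrosynthesis: the phenol C6–O is traced back to C6–B, then the benzene ring is cut at C4a–C8a, C5–C6 and C7–C8 ([2+2+2]). This leaves an open-chain 1,7-diyne (the 1-propynyl ether of a tertiary alcohol that carries a but-3-ynyl arm) and ethynylboronic acid pinacol ester. The tertiary alcohol is cut at C1'–C2' into a C15 bromide and an epoxy-alkyne.
- Enabling feature: the benzene ring divides into three two-carbon alkyne units, C8/C8a, C4a/C5 and C6/C7. The first two are already tied together through O1–C2–C3–C4, and O1 already sits on the stereogenic quaternary C2.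
- Forward order: the side chain (steps 1–5) and the epoxide (steps 6–10) are made separately and joined at C1'–C2' by Grignard opening of the epoxide. The ynol ether is then put on the tertiary oxygen, the dihydropyran and benzene rings close together in one cyclotrimerisation, and C–B oxidation ends the route.
- Stereochemistry: C8' is bought in (R)-citronellyl bromide. C4' comes from Ru(OAc)2[(S)-BINAP] hydrogenation of an E-allylic alcohol made by syn-carboalumination. C2 comes from Sharpless epoxidation of methallyl alcohol with D-(−)-diisopropyl tartrate, and its C–O bond is never broken afterwards.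

Key step: step 15

Remark: by the CIP rules the target is (2R,4'R,8'S); 8' reads S only because the 11',12'-alkene branch outranks the saturated branch, and its spatial arrangement is that of the stereocentre of (R)-citronellyl bromide.
Remark: the alkyne of the epoxide fragment is capped with triisopropylsilyl, because the cap must survive a potassium alkoxide (step 12) and n-BuLi (step 13) and because its bulk steers the lithiated propyne to propargylic attack.
Remark: (R)-citronellyl bromide, 1-(triisopropylsilyl)propyne and ethynylboronic acid pinacol ester are taken to be purchasable.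

**Route**

Step 1
Reactants: 1 (R)-citronellyl bromide [(6R)-8-bromo-2,6-dimethyloct-2-ene]; 2 1-(trimethylsilyl)propyne
Product: 4 trimethyl[(6S)-6,10-dimethylundec-9-en-1-yn-1-yl]silane, via 3-lithio-1-(trimethylsilyl)propyne 3 (not isolated)
Conditions: 2, n-BuLi, THF, −78 to −20 °C; then 1, −78 °C to rt
Reagents that add atoms: none
Why: Propargyl-anion alkylation: n-BuLi deprotonates 2 at the methyl group and the lithium reagent 3 should displace the primary bromide of 1 in an SN2 reaction mainly through its propargylic carbon, leaving the methyl-bearing stereocentre untouched (its descriptor reads S in 4 only because the CIP priorities change).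

Step 2
Reactants: 4 trimethyl[(6S)-6,10-dimethylundec-9-en-1-yn-1-yl]silane
Product: 5 (6S)-6,10-dimethylundec-9-en-1-yne
Conditions: K2CO3, MeOH, rt
Reagents that add atoms: none
Why: Base-catalysed methanolysis of the C(sp)–Si bond (protodesilylation) should free the terminal alkyne and leave the trisubstituted alkene alone.

Step 3
Reactants: 5 (6S)-6,10-dimethylundec-9-en-1-yne
Product: 8 (2E,7S)-3,7,11-trimethyldodeca-2,10-dien-1-ol, via alkenyldimethylalane 6 (not isolated), via lithium alkenylalanate 7 (not isolated)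
Conditions: Me3Al, Cp2ZrCl2 (25 mol%), CH2Cl2, 0 °C to rt; excess Me3Al removed in vacuo; n-BuLi, THF, −78 to 0 °C; (CH2O)n, rt; aq HCl
Reagents that add atoms: trimethylaluminium, C[Al](C)C; paraformaldehyde (as formaldehyde), C=O
Why: Negishi zirconium-catalysed carboalumination adds methyl and aluminium syn across the terminal alkyne with aluminium at the terminal carbon, and hydroxymethylation of the derived alanate with formaldehyde occurs with retention at the alkenyl carbon, so the E-allylic alcohol is expected and the isolated alkene is not carbometalated.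

Step 4
Reactants: 8 (2E,7S)-3,7,11-trimethyldodeca-2,10-dien-1-ol
Product: 9 (3R,7S)-3,7,11-trimethyldodec-10-en-1-ol
Conditions: H2 (100 atm), Ru(OAc)2[(S)-BINAP] (0.5 mol%), MeOH, 20 °C
Reagents that add atoms: none
Why: Noyori hydroxyl-directed asymmetric hydrogenation: the allylic hydroxyl binds the ruthenium–BINAP catalyst and the (S)-ligand should deliver hydrogen to the face of the E-alkene that gives 3R (the sense in which geraniol gives (R)-citronellol), while the remote trisubstituted alkene, which has no directing group, stays.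

Step 5
Reactants: 9 (3R,7S)-3,7,11-trimethyldodec-10-en-1-ol
Product: 10 (6S,10R)-12-bromo-2,6,10-trimethyldodec-2-ene
Conditions: CBr4, PPh3, CH2Cl2, 0 °C
Reagents that add atoms: tetrabromomethane, BrC(Br)(Br)Br
Why: Appel reaction, in which the alkoxyphosphonium ion of the primary alcohol is displaced by bromide under neutral conditions that touch neither the alkene nor the stereocentres.

Step 6
Reactants: 11 methallyl alcohol (2-methylprop-2-en-1-ol)
Product: 12 (R)-2-methylglycidol {[(2R)-2-methyloxiran-2-yl]methanol}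
Conditions: Ti(OiPr)4 (5 mol%), D-(−)-diisopropyl tartrate (6 mol%), cumene hydroperoxide, 3 Å molecular sieves, CH2Cl2, −20 °C; distillation
Reagents that add atoms: cumene hydroperoxide, CC(C)(OO)c1ccccc1
Why: Sharpless asymmetric epoxidation of a 2-substituted allylic alcohol, in which the titanium–D-(−)-tartrate complex should deliver oxygen to the alkene face that gives the R epoxy alcohol and thereby sets the quaternary carbon that becomes C2.

Step 7
Reactants: 12 (R)-2-methylglycidol
Product: 13 (2S)-2-methyl-2-[(triphenylmethoxy)methyl]oxirane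
Conditions: Ph3CCl, Et3N, DMAP (cat.), CH2Cl2, 0 °C to rt
Reagents that add atoms: trityl chloride, ClC(c1ccccc1)(c1ccccc1)c1ccccc1
Why: Tritylation of the primary alcohol under amine base (SN1-type O-alkylation by the trityl cation) protects the hydroxyl against the organolithium of step 8 without opening the epoxide, and the descriptor reads S only through the change in CIP priorities.

Step 8
Reactants: 13 (2S)-2-methyl-2-[(triphenylmethoxy)methyl]oxirane; 14 1-(triisopropylsilyl)propyne
Product: 16 (2S)-2-methyl-1-(triphenylmethoxy)-6-[tri(propan-2-yl)silyl]hex-5-yn-2-ol, via 3-lithio-1-(triisopropylsilyl)propyne 15 (not isolated)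
Conditions: 14, n-BuLi, THF, −20 to 0 °C; then 13, DMPU, −20 °C to rt; H2O
Reagents that add atoms: none
Why: SN2 ring opening of the 2,2-disubstituted epoxide at its CH2 terminus by the propargylic lithium reagent 15, whose bulky silyl cap should suppress attack through the allenyl terminus; the C–O bond at the quaternary carbon is not involved, so the stereocentre is retained.

Step 9
Reactants: 16 (2S)-2-methyl-1-(triphenylmethoxy)-6-[tri(propan-2-yl)silyl]hex-5-yn-2-ol
Product: 17 (2S)-2-methyl-6-[tri(propan-2-yl)silyl]hex-5-yne-1,2-diol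
Conditions: TsOH·H2O (10 mol%), MeOH/CH2Cl2 1:1, rt
Reagents that add atoms: none
Why: Acid-catalysed methanolysis of the trityl ether (SN1 cleavage through the trityl cation) under conditions mild enough for the alkynylsilane and the tertiary alcohol.

Step 10
Reactants: 17 (2S)-2-methyl-6-[tri(propan-2-yl)silyl]hex-5-yne-1,2-diol
Product: 19 {4-[(2S)-2-methyloxiran-2-yl]but-1-yn-1-yl}tri(propan-2-yl)silane, via primary tosylate 18 (not isolated)
Conditions: TsCl, Et3N, Bu2SnO (2 mol%), CH2Cl2, 0 °C to rt; solvent exchange; NaH, THF, 0 °C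
Reagents that add atoms: none
Why: Tin-catalysed selective monosulfonylation of the primary hydroxyl of the 1,2-diol followed by intramolecular Williamson etherification (3-exo-tet) through the tertiary alkoxide should close the new epoxide with the bond between oxygen and the quaternary carbon intact, so that the two CH2 groups have exchanged roles and the configuration is kept.

Step 11
Reactants: 10 (6S,10R)-12-bromo-2,6,10-trimethyldodec-2-ene; 19 {4-[(2S)-2-methyloxiran-2-yl]but-1-yn-1-yl}tri(propan-2-yl)silane
Product: 21 (5R,9R,13S)-5,9,13,17-tetramethyl-1-[tri(propan-2-yl)silyl]octadec-16-en-1-yn-5-ol, via Grignard reagent 20 (not isolated)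
Conditions: 10, Mg, THF, 40 °C; then CuI (10 mol%), 19, THF, −30 to 0 °C; H2O
Reagents that add atoms: none
Why: Copper-catalysed Grignard opening of the terminal epoxide (SN2 at CH2) forms the C1'–C2' bond, the silylated alkyne and the trisubstituted alkene being inert to the reagent and no stereocentre being touched.

Step 12
Reactants: 21 (5R,9R,13S)-5,9,13,17-tetramethyl-1-[tri(propan-2-yl)silyl]octadec-16-en-1-yn-5-ol; 22 trichloroethylene
Product: 24 {(5R,9R,13S)-5-{[(E)-1,2-dichloroethenyl]oxy}-5,9,13,17-tetramethyloctadec-16-en-1-yn-1-yl}tri(propan-2-yl)silane, via potassium alkoxide 23 (not isolated)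
Conditions: KH, THF, 0 °C to rt; then 22, −50 °C to rt
Reagents that add atoms: none
Why: Addition–elimination of the potassium alkoxide on trichloroethylene, most probably by base-induced loss of HCl to dichloroacetylene and anti addition of the alkoxide across it, should give the E-1,2-dichlorovinyl ether, a slim linear electrophile being what a hindered tertiary alkoxide needs and the triisopropylsilyl alkyne resisting the alkoxide.

Step 13
Reactants: 24 {(5R,9R,13S)-5-{[(E)-1,2-dichloroethenyl]oxy}-5,9,13,17-tetramethyloctadec-16-en-1-yn-1-yl}tri(propan-2-yl)silane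
Product: 27 {(5R,9R,13S)-5,9,13,17-tetramethyl-5-(prop-1-yn-1-yloxy)octadec-16-en-1-yn-1-yl}tri(propan-2-yl)silane, via chloroethynyl ether 25 (not isolated), via lithium alkynyl ether 26 (not isolated)
Conditions: n-BuLi (2.4 equiv), THF, −78 to −40 °C; then MeI, HMPA, −40 to 0 °C; cold work-up, Et3N-deactivated silica
Reagents that add atoms: iodomethane, CI
Why: Dehydrochlorination by n-BuLi gives chloroethynyl ether 25, chlorine–lithium exchange with a second equivalent gives acetylide 26, and SN2 C-methylation of this acetylide with iodomethane in the presence of HMPA (acetylide alkylation) installs the carbon that becomes the C8 methyl.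

Step 14
Reactants: 27 {(5R,9R,13S)-5,9,13,17-tetramethyl-5-(prop-1-yn-1-yloxy)octadec-16-en-1-yn-1-yl}tri(propan-2-yl)silane
Product: 28 (5R,9R,13S)-5,9,13,17-tetramethyl-5-(prop-1-yn-1-yloxy)octadec-16-en-1-yne
Conditions: TBAF, THF, 0 °C
Reagents that add atoms: none
Why: Fluoride-induced protodesilylation of the alkynylsilane, run cold and without acid because the ynol ether is stable to base but hydrates under acid and fragments on heating.

Step 15
Reactants: 28 (5R,9R,13S)-5,9,13,17-tetramethyl-5-(prop-1-yn-1-yloxy)octadec-16-en-1-yne; 29 ethynylboronic acid pinacol ester (2-ethynyl-4,4,5,5-tetramethyl-1,3,2-dioxaborolane)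
Product: 30 2-{(2R)-2,8-dimethyl-2-[(4R,8S)-4,8,12-trimethyltridec-11-en-1-yl]-3,4-dihydro-2H-chromen-6-yl}-4,4,5,5-tetramethyl-1,3,2-dioxaborolane
Conditions: Cp*RuCl(cod) (10 mol%), 29 (3 equiv), ClCH2CH2Cl, 20 °C, slow addition of 28
Reagents that add atoms: none
Why: This is a transition-metal-catalysed [2+2+2] cyclotrimerisation of a tethered diyne with a monoalkyne, a reaction type established for 1,6- and 1,7-diynes with Cp*RuCl(cod) and, separately, for alkynyl ethers and alkynylboronates as partners. The Cp*RuCl fragment (divalent ruthenium) binds both alkynes of 28 and couples them oxidatively at C4a and C8a to a ruthenacyclopentadiene (formally tetravalent ruthenium) whose metal-bound carbons are C5 and C8, which closes the dihydropyran ring (O1, C2, C3, C4, C4a, C8a) as a six-membered ring on the metal, helped by the gem-disubstituted C2. Insertion of 29 and reductive elimination then form C5–C6 and C7–C8 and close the benzene ring, aromatisation making the sequence irreversible. No stereocentre is created, and C2 keeps its configuration because the O1–C2 bond is already in place and nothing in the cycle ionises it. The selectivity needed is regiochemical, boron at C6 and not at C7: the carbon that bears the bulky pinacolboryl group should bond to the unsubstituted C5 terminus and the CH end to the methyl-bearing C8, the meta relationship that this catalyst normally gives with diynes substituted at one terminus. Ambient temperature, an excess of 29 and slow addition of 28 are chosen to keep retro-ene loss of methylketene from the tertiary-alkyl ynol ether and homocoupling of the diyne in check.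

Step 16
Reactants: 30 2-{(2R)-2,8-dimethyl-2-[(4R,8S)-4,8,12-trimethyltridec-11-en-1-yl]-3,4-dihydro-2H-chromen-6-yl}-4,4,5,5-tetramethyl-1,3,2-dioxaborolane
Product: 31 (2R)-2,8-dimethyl-2-[(4R,8S)-4,8,12-trimethyltridec-11-en-1-yl]-3,4-dihydro-2H-chromen-6-ol (target)
Conditions: NaBO3·4H2O, THF/H2O 1:1, 20 °C, degassed
Reagents that add atoms: sodium perborate tetrahydrate, [Na+].[O-]OB=O.O.O.O.O
Why: Oxidation of the aryl C–B bond (1,2-migration of the aryl group from boron to oxygen in the peroxoborate adduct, then hydrolysis) should give the phenol under mildly basic conditions that do not epoxidise the trisubstituted alkene.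

**Compound list**

1 | (R)-citronellyl bromide, (6R)-8-bromo-2,6-dimethyloct-2-ene | CC(C)=CCC[C@@H](C)CCBr | starting material
2 | 1-(trimethylsilyl)propyne | CC#C[Si](C)(C)C | starting material
3 | 3-lithio-1-(trimethylsilyl)propyne | [Li]CC#C[Si](C)(C)C | intermediate
4 | trimethyl[(6S)-6,10-dimethylundec-9-en-1-yn-1-yl]silane | CC(C)=CCC[C@@H](C)CCCC#C[Si](C)(C)C | intermediate
5 | (6S)-6,10-dimethylundec-9-en-1-yne | CC(C)=CCC[C@@H](C)CCCC#C | intermediate
6 | dimethyl[(1E,6S)-2,6,10-trimethylundeca-1,9-dien-1-yl]alumane | CC(C)=CCC[C@@H](C)CCC/C(C)=C/[Al](C)C | intermediate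
7 | lithium butyl(dimethyl)[(1E,6S)-2,6,10-trimethylundeca-1,9-dien-1-yl]aluminate | CC(C)=CCC[C@@H](C)CCC/C(C)=C/[Al-](C)(C)CCCC.[Li+] | intermediate
8 | (2E,7S)-3,7,11-trimethyldodeca-2,10-dien-1-ol | CC(C)=CCC[C@@H](C)CCC/C(C)=C/CO | intermediate
9 | (3R,7S)-3,7,11-trimethyldodec-10-en-1-ol | CC(C)=CCC[C@@H](C)CCC[C@@H](C)CCO | intermediate
10 | (6S,10R)-12-bromo-2,6,10-trimethyldodec-2-ene | CC(C)=CCC[C@@H](C)CCC[C@@H](C)CCBr | intermediate
11 | methallyl alcohol (2-methylprop-2-en-1-ol) | CC(=C)CO | starting material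
12 | (R)-2-methylglycidol, [(2R)-2-methyloxiran-2-yl]methanol | OC[C@]1(C)CO1 | intermediate
13 | (2S)-2-methyl-2-[(triphenylmethoxy)methyl]oxirane | c1ccccc1C(c1ccccc1)(c1ccccc1)OC[C@]2(C)CO2 | intermediate
14 | 1-(triisopropylsilyl)propyne | CC#C[Si](C(C)C)(C(C)C)C(C)C | starting material
15 | 3-lithio-1-(triisopropylsilyl)propyne | [Li]CC#C[Si](C(C)C)(C(C)C)C(C)C | intermediate
16 | (2S)-2-methyl-1-(triphenylmethoxy)-6-[tri(propan-2-yl)silyl]hex-5-yn-2-ol | c1ccccc1C(c1ccccc1)(c1ccccc1)OC[C@@](C)(O)CCC#C[Si](C(C)C)(C(C)C)C(C)C | intermediate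
17 | (2S)-2-methyl-6-[tri(propan-2-yl)silyl]hex-5-yne-1,2-diol | OC[C@@](C)(O)CCC#C[Si](C(C)C)(C(C)C)C(C)C | intermediate
18 | [(2S)-2-hydroxy-2-methyl-6-[tri(propan-2-yl)silyl]hex-5-yn-1-yl] 4-methylbenzenesulfonate | Cc1ccc(cc1)S(=O)(=O)OC[C@@](C)(O)CCC#C[Si](C(C)C)(C(C)C)C(C)C | intermediate
19 | {4-[(2S)-2-methyloxiran-2-yl]but-1-yn-1-yl}tri(propan-2-yl)silane | CC(C)[Si](C(C)C)(C(C)C)C#CCC[C@@]1(C)CO1 | intermediate
20 | [(3R,7S)-3,7,11-trimethyldodec-10-en-1-yl]magnesium bromide | CC(C)=CCC[C@@H](C)CCC[C@@H](C)CC[Mg]Br | intermediate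
21 | (5R,9R,13S)-5,9,13,17-tetramethyl-1-[tri(propan-2-yl)silyl]octadec-16-en-1-yn-5-ol | CC(C)=CCC[C@@H](C)CCC[C@@H](C)CCC[C@](O)(C)CCC#C[Si](C(C)C)(C(C)C)C(C)C | intermediate
22 | trichloroethylene | ClC=C(Cl)Cl | starting material
23 | potassium (5R,9R,13S)-5,9,13,17-tetramethyl-1-[tri(propan-2-yl)silyl]octadec-16-en-1-yn-5-olate | CC(C)=CCC[C@@H](C)CCC[C@@H](C)CCC[C@]([O-])(C)CCC#C[Si](C(C)C)(C(C)C)C(C)C.[K+] | intermediate
24 | {(5R,9R,13S)-5-{[(E)-1,2-dichloroethenyl]oxy}-5,9,13,17-tetramethyloctadec-16-en-1-yn-1-yl}tri(propan-2-yl)silane | CC(C)=CCC[C@@H](C)CCC[C@@H](C)CCC[C@](O/C(Cl)=C\Cl)(C)CCC#C[Si](C(C)C)(C(C)C)C(C)C | intermediate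
25 | {(5R,9R,13S)-5-[(chloroethynyl)oxy]-5,9,13,17-tetramethyloctadec-16-en-1-yn-1-yl}tri(propan-2-yl)silane | CC(C)=CCC[C@@H](C)CCC[C@@H](C)CCC[C@](OC#CCl)(C)CCC#C[Si](C(C)C)(C(C)C)C(C)C | intermediate
26 | lithium acetylide of the ethynyl ether, {[(5R,9R,13S)-5,9,13,17-tetramethyl-1-[tri(propan-2-yl)silyl]octadec-16-en-1-yn-5-yl]oxy}ethynyllithium | CC(C)=CCC[C@@H](C)CCC[C@@H](C)CCC[C@](OC#C[Li])(C)CCC#C[Si](C(C)C)(C(C)C)C(C)C | intermediate
27 | {(5R,9R,13S)-5,9,13,17-tetramethyl-5-(prop-1-yn-1-yloxy)octadec-16-en-1-yn-1-yl}tri(propan-2-yl)silane | CC(C)=CCC[C@@H](C)CCC[C@@H](C)CCC[C@](OC#CC)(C)CCC#C[Si](C(C)C)(C(C)C)C(C)C | intermediate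
28 | (5R,9R,13S)-5,9,13,17-tetramethyl-5-(prop-1-yn-1-yloxy)octadec-16-en-1-yne | CC(C)=CCC[C@@H](C)CCC[C@@H](C)CCC[C@](OC#CC)(C)CCC#C | intermediate
29 | ethynylboronic acid pinacol ester (2-ethynyl-4,4,5,5-tetramethyl-1,3,2-dioxaborolane) | C#CB1OC(C)(C)C(C)(C)O1 | starting material
30 | 2-{(2R)-2,8-dimethyl-2-[(4R,8S)-4,8,12-trimethyltridec-11-en-1-yl]-3,4-dihydro-2H-chromen-6-yl}-4,4,5,5-tetramethyl-1,3,2-dioxaborolane | CC(C)=CCC[C@@H](C)CCC[C@@H](C)CCC[C@]1(C)CCc2cc(B3OC(C)(C)C(C)(C)O3)cc(C)c2O1 | intermediate
31 | (2R)-2,8-dimethyl-2-[(4R,8S)-4,8,12-trimethyltridec-11-en-1-yl]-3,4-dihydro-2H-chromen-6-ol | CC(C)=CCC[C@@H](C)CCC[C@@H](C)CCC[C@]1(C)CCc2cc(O)cc(C)c2O1 | target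

**Count and risks**

Total step count: 16.
Longest linear sequence: 11 steps (steps 1–5, then 11–16; the epoxide branch, steps 6–10 then 11–16, is equally long).

Steps most likely to fail:

1. Step 15. Homocoupling of the diyne and trimerisation of the boronate may outrun the cross reaction; the orientation of insertion that places boron at C6 may erode; the ynol ether may fragment by retro-ene reaction before it is consumed. The fallback sets out from epoxide 13 and returns at boronate 30; it makes the chroman without an ynol ether, by intramolecular C–O coupling of the tertiary alcohol. Epoxide 13 is opened at CH2 (CuI cat., THF, −20 °C) by (2-bromo-3-methylbenzyl)magnesium bromide F1, prepared from purchased 2-bromo-1-(bromomethyl)-3-methylbenzene and Mg in Et2O at 0 °C, to give (2S)-4-(2-bromo-3-methylphenyl)-2-methyl-1-(triphenylmethoxy)butan-2-ol F2. Detritylation (TsOH, MeOH) gives (2S)-4-(2-bromo-3-methylphenyl)-2-methylbutane-1,2-diol F3. Its primary tosylate [(2S)-4-(2-bromo-3-methylphenyl)-2-hydroxy-2-methylbutyl] 4-methylbenzenesulfonate F4 (TsCl, Et3N, Bu2SnO cat.) is closed with NaH in THF to (2S)-2-[2-(2-bromo-3-methylphenyl)ethyl]-2-methyloxirane F5. Grignard reagent 20 with CuI opens this epoxide at CH2 to (3R,7R,11S)-1-(2-bromo-3-methylphenyl)-3,7,11,15-tetramethylhexadec-14-en-3-ol F6. Buchwald–Hartwig-type intramolecular etherification (Pd(OAc)2, [1,1'-binaphthalen]-2-yldi-tert-butylphosphine, Cs2CO3, toluene, 80 °C) forms O1–C8a with O1–C2 intact and gives (2R)-2,8-dimethyl-2-[(4R,8S)-4,8,12-trimethyltridec-11-en-1-yl]-3,4-dihydro-2H-chromene F7. Iridium-catalysed C–H borylation ([Ir(OMe)(cod)]2, 4,4'-di-tert-butyl-2,2'-bipyridine, B2pin2, hexane, 60 °C) should go to C6, the only aromatic C–H without an ortho substituent, and gives 30.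

2. Step 12. The hindered tertiary alkoxide may add too slowly, so that base-induced decomposition of the chlorinated electrophile outruns ether formation. The fallback sets out from alcohol 21 and returns at propynyl ether 27; it forms the enol ether carbon–carbon bond at an unhindered formyl carbon instead of asking the alkoxide to attack. Alcohol 21 is formylated (acetic formic anhydride, pyridine, 0 °C) to (5R,9R,13S)-5,9,13,17-tetramethyl-1-[tri(propan-2-yl)silyl]octadec-16-en-1-yn-5-yl formate F8. Wittig-type dichloromethylenation (PPh3, CCl4, THF, 60 °C) gives {(5R,9R,13S)-5-[(2,2-dichloroethenyl)oxy]-5,9,13,17-tetramethyloctadec-16-en-1-yn-1-yl}tri(propan-2-yl)silane F9. Treatment with n-BuLi and then MeI/HMPA as in step 13, through 25 and 26, gives 27.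

3. Step 8. The lithiated propyne may attack through its allenyl terminus, or the opening of the hindered 2,2-disubstituted epoxide may be sluggish. The fallback sets out from epoxide 13 and returns at alcohol 16; it puts the extra carbon into the electrophile and uses a non-ambident acetylide. Corey–Chaykovsky-type ring expansion of 13 with dimethylsulfoxonium methylide (Me3S(O)I, KOtBu, t-BuOH, 70 °C) gives (2S)-2-methyl-2-[(triphenylmethoxy)methyl]oxetane F10, with the quaternary C–O bond untouched. Lithium (triisopropylsilyl)acetylide F11, made from ethynyltri(propan-2-yl)silane and n-BuLi, with BF3·OEt2 in THF at −78 °C opens the oxetane at its CH2–O carbon and gives 16.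

**Further compounds**

F1 | step 15 | (2-bromo-3-methylbenzyl)magnesium bromide | Cc1cccc(C[Mg]Br)c1Br
F2 | step 15 | (2S)-4-(2-bromo-3-methylphenyl)-2-methyl-1-(triphenylmethoxy)butan-2-ol | c1ccccc1C(c1ccccc1)(c1ccccc1)OC[C@@](C)(O)CCc1cccc(C)c1Br
F3 | step 15 | (2S)-4-(2-bromo-3-methylphenyl)-2-methylbutane-1,2-diol | OC[C@@](C)(O)CCc1cccc(C)c1Br
F4 | step 15 | [(2S)-4-(2-bromo-3-methylphenyl)-2-hydroxy-2-methylbutyl] 4-methylbenzenesulfonate | Cc1ccc(cc1)S(=O)(=O)OC[C@@](C)(O)CCc1cccc(C)c1Br
F5 | step 15 | (2S)-2-[2-(2-bromo-3-methylphenyl)ethyl]-2-methyloxirane | Cc1cccc(CC[C@@]2(C)CO2)c1Br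
F6 | step 15 | (3R,7R,11S)-1-(2-bromo-3-methylphenyl)-3,7,11,15-tetramethylhexadec-14-en-3-ol | CC(C)=CCC[C@@H](C)CCC[C@@H](C)CCC[C@](O)(C)CCc1cccc(C)c1Br
F7 | step 15 | (2R)-2,8-dimethyl-2-[(4R,8S)-4,8,12-trimethyltridec-11-en-1-yl]-3,4-dihydro-2H-chromene | CC(C)=CCC[C@@H](C)CCC[C@@H](C)CCC[C@]1(C)CCc2cccc(C)c2O1
F8 | step 12 | (5R,9R,13S)-5,9,13,17-tetramethyl-1-[tri(propan-2-yl)silyl]octadec-16-en-1-yn-5-yl formate | CC(C)=CCC[C@@H](C)CCC[C@@H](C)CCC[C@](OC=O)(C)CCC#C[Si](C(C)C)(C(C)C)C(C)C
F9 | step 12 | {(5R,9R,13S)-5-[(2,2-dichloroethenyl)oxy]-5,9,13,17-tetramethyloctadec-16-en-1-yn-1-yl}tri(propan-2-yl)silane | CC(C)=CCC[C@@H](C)CCC[C@@H](C)CCC[C@](OC=C(Cl)Cl)(C)CCC#C[Si](C(C)C)(C(C)C)C(C)C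
F10 | step 8 | (2S)-2-methyl-2-[(triphenylmethoxy)methyl]oxetane | c1ccccc1C(c1ccccc1)(c1ccccc1)OC[C@]2(C)CCO2
F11 | step 8 | lithium (triisopropylsilyl)acetylide | [Li]C#C[Si](C(C)C)(C(C)C)C(C)C
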